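The C3–C4 bond of the oxolane ring is read as the former C=C of a butenolide. Its carbonyl carbon ends as the hydroxymethyl arm on C3 and its γ acetal carbon as C5, while the two neighbours, C2 and the benzylic CH2 on C4, are both former aromatic aldehyde carbons. A lithiated vanillin dithiane (polarity reversal) adds 1,4 to (5R)-menthyloxyfuranone and the enolate is trapped by a syringaldehyde ether. One flask thus forms the C4–CH2(benzylic) and C2–C3 bonds and sets C3 and C4. The precursors are a silyl-protected aryl dithiane, the chiral butenolide and a silyl-protected aldehyde.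

Key step: step 4

Remark: oxolane numbering is O1, C2 (syringyl), C3 (CH2O arm), C4 (guaiacylmethyl), C5; the target is (2S,3R,4R).
Remark: the phenols are carried as triisopropylsilyl (TIPS) ethers, not benzyl ethers, so that no hydrogenolysis is needed next to the benzylic C2–O1 bond or the cinnamate alkene, Raney Ni meets no O-benzyl group, and only one free phenol is present in the esterification.
Remark: the carbinol carbon made in step 4 is written as (S) for definiteness; its epimer, if formed, is carried along unseparated, because step 7 erases this centre.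

Step 1
Reactants: 1 vanillin
Product: 2 2-(4-hydroxy-3-methoxyphenyl)-1,3-dithiane
Conditions: HS(CH2)3SH, BF3·OEt2 (cat.), CH2Cl2, 0 °C → rt
Reagents that add atoms: 1,3-propanedithiol, SMILES SCCCS
Why: Lewis-acid-catalysed dithioacetalisation of an aromatic aldehyde, which tolerates the free phenol and creates no stereocentre.

Step 2
Reactants: 2 2-(4-hydroxy-3-methoxyphenyl)-1,3-dithiane
Product: 3 2-[3-methoxy-4-(triisopropylsilyloxy)phenyl]-1,3-dithiane
Conditions: TIPSCl, imidazole, DMF, rt
Reagents that add atoms: triisopropylsilyl chloride (TIPSCl), SMILES CC(C)[Si](Cl)(C(C)C)C(C)C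
Why: Imidazole-promoted O-silylation of a phenol, giving a bulky aryl silyl ether that should withstand n-BuLi, Raney Ni and LiAlH4 in the later steps.

Step 3
Reactants: 4 syringaldehyde
Product: 5 3,5-dimethoxy-4-(triisopropylsilyloxy)benzaldehyde
Conditions: TIPSCl, imidazole, DMF, rt → 40 °C
Reagents that add atoms: triisopropylsilyl chloride (TIPSCl), SMILES CC(C)[Si](Cl)(C(C)C)C(C)C
Why: The same O-silylation on the acidic, doubly flanked phenol, where gentle warming should offset the hindrance and the aldehyde is not touched.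

Step 4
Reactants: 3 2-[3-methoxy-4-(triisopropylsilyloxy)phenyl]-1,3-dithiane; 6 (5R)-5-(l-menthyloxy)furan-2(5H)-one; 5 3,5-dimethoxy-4-(triisopropylsilyloxy)benzaldehyde
Product: 9 (3S,4R,5R)-3-[(S)-[3,5-dimethoxy-4-(triisopropylsilyloxy)phenyl](hydroxy)methyl]-4-{2-[3-methoxy-4-(triisopropylsilyloxy)phenyl]-1,3-dithian-2-yl}-5-(l-menthyloxy)dihydrofuran-2(3H)-one, via lithiated dithiane 7 (not isolated), via lithium lactone enolate 8 (not isolated)
Conditions: n-BuLi, THF, −78 → −30 °C; 6, −78 °C; 5, −78 °C; AcOH, −78 °C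
Reagents that add atoms: none
Why: n-BuLi removes the dithiane C2–H of 3, turning the former aldehyde carbon into the sulfur-stabilised benzylic nucleophile 7, which adds in Michael fashion to C4 of butenolide 6 to give lithium enolate 8; this enolate then adds at C3 to the non-enolisable aldehyde 5 (aldol addition), and cold AcOH protonates the aldolate before it can revert. The closest known reaction type is the tandem conjugate addition–enolate trapping of lithiated 2-aryl-1,3-dithianes on butenolides and 5-alkoxybutenolides with aromatic aldehydes as the electrophile. No ring is closed; the two new C–C bonds are C4–C(dithiane) and C3–CH(OH)Ar. The C4 centre is dictated by the C5 acetal centre, the nucleophile entering anti to the menthyloxy group, and the C3 centre by the new bulky C4 dithianyl group, the aldehyde entering on the opposite face, which should give the 3,4-trans-4,5-trans lactone (3S,4R,5R); the carbinol centre is not reliably controlled and need not be. The step needs 1,4- over 1,2-addition, which the soft, charge-delocalised aryl dithiane anion in THF at −78 °C should secure, and two facial selectivities, which the nearly planar five-membered ring secures because each existing substituent shields one face.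

Step 5
Reactants: 9 the tandem adduct of step 4
Product: 10 (3S,4R,5R)-3-[(S)-[3,5-dimethoxy-4-(triisopropylsilyloxy)phenyl](hydroxy)methyl]-4-[3-methoxy-4-(triisopropylsilyloxy)benzyl]-5-(l-menthyloxy)dihydrofuran-2(3H)-one
Conditions: Raney Ni (W-2, washed neutral), EtOH, rt → 50 °C
Reagents that add atoms: none
Why: Raney Ni desulfurisation (hydrogenolytic C–S cleavage) turns the benzylic dithioketal carbon into CH2 while aryl silyl ethers, acetal and lactone are inert, and neutral catalyst at moderate temperature should spare the benzylic carbinol and avoid retro-aldol or epimerisation at C3, so no stereocentre changes.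

Step 6
Reactants: 10 the desulfurised lactone acetal of step 5
Product: 12 (2R,3R)-2-[(S)-[3,5-dimethoxy-4-(triisopropylsilyloxy)phenyl](hydroxy)methyl]-3-[3-methoxy-4-(triisopropylsilyloxy)benzyl]butane-1,4-diol, via ring-opened hydroxy aldehyde 11 (not isolated)
Conditions: LiAlH4, THF, 0 °C; then H2O, aq NaOH
Reagents that add atoms: none
Why: Hydride reduction of a lactone acetal, in which the carbonyl is reduced to the primary alkoxide, the freed hemiacetal oxygen expels menthoxide to unmask the acetal carbon as aldehyde 11 (as its aluminium alkoxide), and this is reduced at once, so both CH centres keep their configuration and the hindered aryl TIPS ethers should survive at 0 °C.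

Step 7
Reactants: 12 the triol of step 6
Product: 14 [(2S,3R,4R)-2-[3,5-dimethoxy-4-(triisopropylsilyloxy)phenyl]-4-[3-methoxy-4-(triisopropylsilyloxy)benzyl]oxolan-3-yl]methanol, via benzylic cation 13 (not isolated)
Conditions: CSA (cat.), CH2Cl2, 0 °C → rt
Reagents that add atoms: none
Why: Acid-catalysed SN1 cycloetherification, in which the electron-rich benzylic carbinol ionises to cation 13 and the 1,4-related primary hydroxyl captures it in a 5-exo closure (the 1,3-related one would give an oxetane), the aryl group settling trans to the C3 hydroxymethyl group under both kinetic and thermodynamic preference, so that C2 becomes (S) from either carbinol epimer.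

Step 8
Reactants: 14 the oxolane alcohol of step 7; 15 (E)-ferulic acid
Product: 17 [(2S,3R,4R)-2-[3,5-dimethoxy-4-(triisopropylsilyloxy)phenyl]-4-[3-methoxy-4-(triisopropylsilyloxy)benzyl]oxolan-3-yl]methyl (E)-3-(4-hydroxy-3-methoxyphenyl)prop-2-enoate, via alkoxyphosphonium ferulate 16 (not isolated)
Conditions: PPh3, DIAD, THF, 0 °C → rt
Reagents that add atoms: none
Why: Mitsunobu esterification, in which the only aliphatic hydroxyl is activated as oxyphosphonium salt 16 and displaced at its CH2 by the carboxylate, which is far more acidic than the single free phenol and therefore reacts in preference to it, with no stereocentre or alkene geometry involved.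

Step 9
Reactants: 17 the bis-silyl feruloyl ester of step 8
Product: 18 [(2S,3R,4R)-2-(4-hydroxy-3,5-dimethoxyphenyl)-4-(4-hydroxy-3-methoxybenzyl)oxolan-3-yl]methyl (E)-3-(4-hydroxy-3-methoxyphenyl)prop-2-enoate (CNP0289934.1)
Conditions: Bu4NF, AcOH, THF, 0 °C
Reagents that add atoms: none
Why: Fluoride-induced cleavage of both aryl silyl ethers, driven by Si–F bond formation and buffered with AcOH, so that the cinnamate ester, the (E)-alkene and the benzylic oxolane are left alone and no stereocentre is affected.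

Compound list
1 | vanillin | COc1cc(C=O)ccc1O | starting material
2 | 2-(4-hydroxy-3-methoxyphenyl)-1,3-dithiane | COc1cc(C2SCCCS2)ccc1O | intermediate
3 | 2-[3-methoxy-4-(triisopropylsilyloxy)phenyl]-1,3-dithiane | COc1cc(C2SCCCS2)ccc1O[Si](C(C)C)(C(C)C)C(C)C | intermediate
4 | syringaldehyde | COc1cc(C=O)cc(OC)c1O | starting material
5 | 3,5-dimethoxy-4-(triisopropylsilyloxy)benzaldehyde | COc1cc(C=O)cc(OC)c1O[Si](C(C)C)(C(C)C)C(C)C | intermediate
6 | (5R)-5-(l-menthyloxy)furan-2(5H)-one, l-menthyl being (1R,2S,5R)-2-isopropyl-5-methylcyclohexyl | O=C1C=C[C@H](O[C@@H]2C[C@H](C)CC[C@H]2C(C)C)O1 | starting material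
7 | 2-lithio-2-[3-methoxy-4-(triisopropylsilyloxy)phenyl]-1,3-dithiane | [Li]C1(c2ccc(O[Si](C(C)C)(C(C)C)C(C)C)c(OC)c2)SCCCS1 | intermediate (not isolated)
8 | lithium enolate of (4R,5R)-4-{2-[3-methoxy-4-(triisopropylsilyloxy)phenyl]-1,3-dithian-2-yl}-5-(l-menthyloxy)dihydrofuran-2(3H)-one | [Li]OC1=C[C@@H](C2(c3ccc(O[Si](C(C)C)(C(C)C)C(C)C)c(OC)c3)SCCCS2)[C@H](O[C@@H]2C[C@H](C)CC[C@H]2C(C)C)O1 | intermediate (not isolated)
9 | (3S,4R,5R)-3-[(S)-[3,5-dimethoxy-4-(triisopropylsilyloxy)phenyl](hydroxy)methyl]-4-{2-[3-methoxy-4-(triisopropylsilyloxy)phenyl]-1,3-dithian-2-yl}-5-(l-menthyloxy)dihydrofuran-2(3H)-one | O=C1[C@H]([C@H](O)c2cc(OC)c(O[Si](C(C)C)(C(C)C)C(C)C)c(OC)c2)[C@@H](C2(c3ccc(O[Si](C(C)C)(C(C)C)C(C)C)c(OC)c3)SCCCS2)[C@H](O[C@@H]2C[C@H](C)CC[C@H]2C(C)C)O1 | intermediate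
10 | (3S,4R,5R)-3-[(S)-[3,5-dimethoxy-4-(triisopropylsilyloxy)phenyl](hydroxy)methyl]-4-[3-methoxy-4-(triisopropylsilyloxy)benzyl]-5-(l-menthyloxy)dihydrofuran-2(3H)-one | O=C1[C@H]([C@H](O)c2cc(OC)c(O[Si](C(C)C)(C(C)C)C(C)C)c(OC)c2)[C@@H](Cc2ccc(O[Si](C(C)C)(C(C)C)C(C)C)c(OC)c2)[C@H](O[C@@H]2C[C@H](C)CC[C@H]2C(C)C)O1 | intermediate
11 | ring-opened hydroxy aldehyde: (2R,3R)-3-[(S)-aryl(hydroxy)methyl]-4-hydroxy-2-(arylmethyl)butanal with the aryl groups of 10 | OC[C@H]([C@H](O)c1cc(OC)c(O[Si](C(C)C)(C(C)C)C(C)C)c(OC)c1)[C@@H](Cc1ccc(O[Si](C(C)C)(C(C)C)C(C)C)c(OC)c1)C=O | intermediate (not isolated)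
12 | (2R,3R)-2-[(S)-[3,5-dimethoxy-4-(triisopropylsilyloxy)phenyl](hydroxy)methyl]-3-[3-methoxy-4-(triisopropylsilyloxy)benzyl]butane-1,4-diol | OC[C@H]([C@H](O)c1cc(OC)c(O[Si](C(C)C)(C(C)C)C(C)C)c(OC)c1)[C@@H](Cc1ccc(O[Si](C(C)C)(C(C)C)C(C)C)c(OC)c1)CO | intermediate
13 | benzylic cation formed from 12 by loss of water at the carbinol carbon | OC[C@H]([CH+]c1cc(OC)c(O[Si](C(C)C)(C(C)C)C(C)C)c(OC)c1)[C@@H](Cc1ccc(O[Si](C(C)C)(C(C)C)C(C)C)c(OC)c1)CO | intermediate (not isolated)
14 | [(2S,3R,4R)-2-[3,5-dimethoxy-4-(triisopropylsilyloxy)phenyl]-4-[3-methoxy-4-(triisopropylsilyloxy)benzyl]oxolan-3-yl]methanol | OC[C@H]1[C@@H](Cc2ccc(O[Si](C(C)C)(C(C)C)C(C)C)c(OC)c2)CO[C@@H]1c1cc(OC)c(O[Si](C(C)C)(C(C)C)C(C)C)c(OC)c1 | intermediate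
15 | (E)-ferulic acid | COc1cc(/C=C/C(=O)O)ccc1O | starting material
16 | alkoxytriphenylphosphonium salt of 14 with ferulate as counter-ion | c1ccc(cc1)[P+](OC[C@H]1[C@@H](Cc2ccc(O[Si](C(C)C)(C(C)C)C(C)C)c(OC)c2)CO[C@@H]1c1cc(OC)c(O[Si](C(C)C)(C(C)C)C(C)C)c(OC)c1)(c1ccccc1)c1ccccc1.COc1cc(/C=C/C([O-])=O)ccc1O | intermediate (not isolated)
17 | [(2S,3R,4R)-2-[3,5-dimethoxy-4-(triisopropylsilyloxy)phenyl]-4-[3-methoxy-4-(triisopropylsilyloxy)benzyl]oxolan-3-yl]methyl (E)-3-(4-hydroxy-3-methoxyphenyl)prop-2-enoate | COc1cc(/C=C/C(=O)OC[C@H]2[C@@H](Cc3ccc(O[Si](C(C)C)(C(C)C)C(C)C)c(OC)c3)CO[C@@H]2c2cc(OC)c(O[Si](C(C)C)(C(C)C)C(C)C)c(OC)c2)ccc1O | intermediate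
18 | [(2S,3R,4R)-2-(4-hydroxy-3,5-dimethoxyphenyl)-4-(4-hydroxy-3-methoxybenzyl)oxolan-3-yl]methyl (E)-3-(4-hydroxy-3-methoxyphenyl)prop-2-enoate (CNP0289934.1) | COc1cc(/C=C/C(=O)OC[C@H]2[C@@H](Cc3ccc(O)c(OC)c3)CO[C@@H]2c2cc(OC)c(O)c(OC)c2)ccc1O | target

Total step count: 9. Longest linear sequence: 8 steps (1, 2, 4, 5, 6, 7, 8, 9).

Steps most likely to fail

Step 4. The lithiated dithiane may attack the lactone carbonyl instead of C4, or the crowded aldolate next to the dithianyl group may revert or form incompletely, leaving the simple conjugate adduct. The fallback separates the two bond formations and changes the enolate metal. It sets out from 3 and 6: the conjugate addition is run alone (n-BuLi, THF, −78 °C, then 6, then AcOH) and the protonated Michael adduct lactone F1 is isolated. F1 is re-enolised with LiN(iPr)2 in THF at −78 °C, which regenerates enolate 8. Transmetalation with ZnCl2 gives the chlorozinc lactone enolate F2, whose chelated aldolate should resist retro-aldol cleavage, and addition of aldehyde 5 then returns the route to 9.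

Step 7. The benzylic cation may be captured by the guaiacyl ring (Friedel–Crafts closure to an aryltetralin) instead of by oxygen, the silyl ethers may be lost under acid, or ionisation may be slow because the twisted silyloxy group donates poorly. The fallback closes the ring through a quinone methide instead. It sets out from 12: Bu4NF/AcOH in THF removes both silyl groups to give the desilylated bisphenol triol F3. Under very mild acid (dilute AcOH in aqueous THF, rt) the free 4-hydroxybenzylic alcohol loses water to the para-quinone methide F4, and the 1,4-related hydroxyl adds to it to give the 2,3-trans bisphenol oxolane alcohol F5. Chemoselective Mitsunobu esterification of F5 with ferulic acid 15 (PPh3, DIAD, THF), the carboxylic acid reacting in preference to the phenols, rejoins the route at 18.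

Step 8. Activation of the β-branched primary alcohol may be slow, so that alkylation of the free phenol of ferulic acid or acylation of the reduced azodicarboxylate competes with ester formation. The fallback uses acyl activation of a phenol-protected acid. It sets out from 15 and 14: ferulic acid is silylated on both oxygens (TIPSCl, imidazole, DMF) to the bis-silylated ferulic acid F6, and the silyl ester alone is cleaved (K2CO3, MeOH/THF/H2O, 0 °C) to give 4-O-TIPS-ferulic acid F7. Steglich esterification of 14 with F7 (EDC·HCl, DMAP, CH2Cl2, rt) gives the tris-silyl feruloyl ester F8. Bu4NF/AcOH in THF, as in step 9, removes all three silyl groups and rejoins the route at 18.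

Further compounds
F1 | step 4 | (4R,5R)-4-{2-[3-methoxy-4-(triisopropylsilyloxy)phenyl]-1,3-dithian-2-yl}-5-(l-menthyloxy)dihydrofuran-2(3H)-one | O=C1C[C@@H](C2(c3ccc(O[Si](C(C)C)(C(C)C)C(C)C)c(OC)c3)SCCCS2)[C@H](O[C@@H]2C[C@H](C)CC[C@H]2C(C)C)O1
F2 | step 4 | chlorozinc enolate of F1 | Cl[Zn]OC1=C[C@@H](C2(c3ccc(O[Si](C(C)C)(C(C)C)C(C)C)c(OC)c3)SCCCS2)[C@H](O[C@@H]2C[C@H](C)CC[C@H]2C(C)C)O1
F3 | step 7 | (2R,3R)-2-[(S)-hydroxy(4-hydroxy-3,5-dimethoxyphenyl)methyl]-3-(4-hydroxy-3-methoxybenzyl)butane-1,4-diol | OC[C@H]([C@H](O)c1cc(OC)c(O)c(OC)c1)[C@@H](Cc1ccc(O)c(OC)c1)CO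
F4 | step 7 | para-quinone methide formed from F3 by loss of water | OC[C@H](C=C1C=C(OC)C(=O)C(OC)=C1)[C@@H](Cc1ccc(O)c(OC)c1)CO
F5 | step 7 | [(2S,3R,4R)-2-(4-hydroxy-3,5-dimethoxyphenyl)-4-(4-hydroxy-3-methoxybenzyl)oxolan-3-yl]methanol | OC[C@H]1[C@@H](Cc2ccc(O)c(OC)c2)CO[C@@H]1c1cc(OC)c(O)c(OC)c1
F6 | step 8 | triisopropylsilyl (E)-3-[3-methoxy-4-(triisopropylsilyloxy)phenyl]prop-2-enoate | COc1cc(/C=C/C(=O)O[Si](C(C)C)(C(C)C)C(C)C)ccc1O[Si](C(C)C)(C(C)C)C(C)C
F7 | step 8 | (E)-3-[3-methoxy-4-(triisopropylsilyloxy)phenyl]prop-2-enoic acid | COc1cc(/C=C/C(=O)O)ccc1O[Si](C(C)C)(C(C)C)C(C)C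
F8 | step 8 | [(2S,3R,4R)-2-[3,5-dimethoxy-4-(triisopropylsilyloxy)phenyl]-4-[3-methoxy-4-(triisopropylsilyloxy)benzyl]oxolan-3-yl]methyl (E)-3-[3-methoxy-4-(triisopropylsilyloxy)phenyl]prop-2-enoate | COc1cc(/C=C/C(=O)OC[C@H]2[C@@H](Cc3ccc(O[Si](C(C)C)(C(C)C)C(C)C)c(OC)c3)CO[C@@H]2c2cc(OC)c(O[Si](C(C)C)(C(C)C)C(C)C)c(OC)c2)ccc1O[Si](C(C)C)(C(C)C)C(C)C
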